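**Plan**

1. The quinone is taken back to its hydroquinone. Its six ring carbons read twice as C(=O)–C(OMe)=C(indolyl), so the four contiguous carbons C(=O)–C(OMe)=C(Ar)–C(–O) map onto a squaric-acid-derived cyclobutenone and the remaining C(OMe)=C(indol-3-yl) pair onto a vinyl arm on its carbinol carbon.
2. Cuts, in order: (a) the ring bond between the indol-3-yl-bearing carbon and its carbonyl neighbour (electrocyclisation); (b) the bond between the carbinol carbon and the methoxyvinyl carbon (carbonyl addition); (c) the cyclobutene–indole C3 bond (Friedel–Crafts on squaric acid dichloride); (d) the indole C7–prenyl bond (Stille); (e) the pyrrole ring of the prenylated indole (Fischer).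
3. Forward: fragment A is the (Z)-enol ether of N-silylated indole-3-carbaldehyde. Fragment B is built as 7-bromo-2-(1,1-dimethylallyl)indole, then prenylated, then joined to the cyclobutenedione. A (as its vinyllithium) adds to B to give a 4-hydroxy-4-alkenylcyclobutenone; the four-membered ring is then expanded thermally to the six-membered hydroquinone ring, and desilylation plus oxidation give the quinone.
4. Stereochemistry: the target has no stereocentre. The (Z)-geometry of the enol ether comes from the Wittig step (isomer separation) and is kept through lithiation; the carbinol centre is racemic and is erased in the ring expansion.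
5. Helpers: the N–Si(i-Pr)3 group on the unsubstituted indole (removed in step 8), the free N–H of the other indole used as its sodium salt to mask the neighbouring carbonyl (released on work-up), and the hydroquinone oxidation level (adjusted in step 8).

Key step: step 7

Remark: 5 and 9 are taken as catalogue chemicals; the single stereocentres of 14 and 16 are formed as racemates and disappear in step 7.

**Step 1**
Reactants: 1 1H-indole-3-carbaldehyde
Product: 2 1-(triisopropylsilyl)-1H-indole-3-carbaldehyde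
Conditions: NaH, THF, 0 °C; then i-Pr3SiCl, 0 °C → rt
Reagents that add atoms: triisopropylsilyl chloride, CC(C)[Si](Cl)(C(C)C)C(C)C
Why: N-silylation of the sodium indolide should proceed cleanly, and the bulky fluoride-labile silyl group later keeps the alkyllithium base away from N–H and C2 of this indole.

**Step 2**
Reactants: 2 1-(triisopropylsilyl)-1H-indole-3-carbaldehyde
Product: 3 3-[(Z)-2-methoxyethenyl]-1-(triisopropylsilyl)-1H-indole
Conditions: MeOCH2PPh3Cl, KN(SiMe3)2, THF, 0 °C; then 2, 0 °C → rt; chromatography on Et3N-deactivated silica to separate the (Z)-isomer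
Reagents that add atoms: (methoxymethyl)triphenylphosphonium chloride, COC[P+](c1ccccc1)(c1ccccc1)c1ccccc1.[Cl-]
Why: The Wittig methoxymethylenation of an aryl aldehyde is expected to give both geometric isomers, of which the (Z)-isomer (vinylic α-H unhindered, indolyl later on the outside of the closing triene) is taken on.

**Step 3**
Reactants: 4 (2-bromophenyl)hydrazine hydrochloride; 5 3,3-dimethylpent-4-en-2-one
Product: 7 7-bromo-2-(2-methylbut-3-en-2-yl)-1H-indole, via hydrazone 6 (not isolated)
Conditions: EtOH, 60 °C; then ZnCl2, AcOH, 100 °C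
Reagents that add atoms: none
Why: In this Fischer indole synthesis the hydrazone can form an ene-hydrazine only toward the methyl group (the other α-carbon is quaternary), so the [3,3]-sigmatropic shift and loss of ammonia should give the 2-tert-alkyl indole with C3–H, with closure at the only free ortho carbon placing bromine at C7.

**Step 4**
Reactants: 7 7-bromo-2-(2-methylbut-3-en-2-yl)-1H-indole
Product: 8 2-(2-methylbut-3-en-2-yl)-7-(3-methylbut-2-en-1-yl)-1H-indole
Conditions: Bu3SnCH2CH=CMe2, Pd(PPh3)4 (5 mol %), DMF, 100 °C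
Reagents that add atoms: tributyl(3-methylbut-2-en-1-yl)stannane, CCCC[Sn](CCCC)(CCCC)CC=C(C)C
Why: Stille coupling of the aryl bromide with the prenylstannane should give the linear prenyl arene, because reductive elimination occurs at the unsubstituted allyl terminus, and the free N–H and the monosubstituted alkene are tolerated.

**Step 5**
Reactants: 8 2-(2-methylbut-3-en-2-yl)-7-(3-methylbut-2-en-1-yl)-1H-indole; 9 3,4-dichlorocyclobut-3-ene-1,2-dione
Product: 11 3-methoxy-4-[2-(2-methylbut-3-en-2-yl)-7-(3-methylbut-2-en-1-yl)-1H-indol-3-yl]cyclobut-3-ene-1,2-dione, via chlorocyclobutenedione 10 (not isolated)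
Conditions: 9, 2,6-di-tert-butylpyridine, CH2Cl2, 0 °C → rt; then MeOH, Et3N, 0 °C → rt
Reagents that add atoms: methanol, CO
Why: Uncatalysed Friedel–Crafts-type addition–elimination of indole C3 (the only free nucleophilic position, the nitrogen being flanked on both sides) on the vinylogous acid chloride, followed by exchange of the second chloride by methanol, should give the methoxy dione while the hindered pyridine keeps HCl away from the two alkenes.

**Step 6**
Reactants: 3 3-[(Z)-2-methoxyethenyl]-1-(triisopropylsilyl)-1H-indole; 11 3-methoxy-4-[2-(2-methylbut-3-en-2-yl)-7-(3-methylbut-2-en-1-yl)-1H-indol-3-yl]cyclobut-3-ene-1,2-dione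
Product: 14 4-hydroxy-2-methoxy-4-{(Z)-1-methoxy-2-[1-(triisopropylsilyl)-1H-indol-3-yl]ethenyl}-3-[2-(2-methylbut-3-en-2-yl)-7-(3-methylbut-2-en-1-yl)-1H-indol-3-yl]cyclobut-2-en-1-one (racemic), via alkenyllithium 12 (not isolated), via sodium indolide 13 (not isolated)
Conditions: 3, t-BuLi, THF, −78 → −40 °C; separately 11, NaH, THF, 0 °C; mix at −78 °C, then −40 °C; sat. aq NH4Cl
Reagents that add atoms: none
Why: This is a 1,2-addition of an α-alkoxyvinyllithium (from ether-directed vinylic deprotonation of the (Z)-enol ether) to a squarate-derived cyclobutenedione, in which the charge of sodium indolide 13 is delocalised through the ring double bond onto the oxygen of the carbonyl next to C–OMe (a vinylogous amidate), so that attack should occur only at the carbonyl next to the indolyl-bearing carbon, and the new carbinol stereocentre is formed as a racemate that step 7 erases.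

**Step 7**
Reactants: 14 4-hydroxy-2-methoxy-4-{(Z)-1-methoxy-2-[1-(triisopropylsilyl)-1H-indol-3-yl]ethenyl}-3-[2-(2-methylbut-3-en-2-yl)-7-(3-methylbut-2-en-1-yl)-1H-indol-3-yl]cyclobut-2-en-1-one
Product: 17 2,5-dimethoxy-3-[2-(2-methylbut-3-en-2-yl)-7-(3-methylbut-2-en-1-yl)-1H-indol-3-yl]-6-[1-(triisopropylsilyl)-1H-indol-3-yl]benzene-1,4-diol, via dienylketene 15 (not isolated), via cyclohexadienone 16 (not isolated)
Conditions: degassed p-xylene, 120 °C, argon
Reagents that add atoms: none
Why: Heating opens the cyclobutenone by conrotatory 4π electrocyclic ring opening to dienylketene 15, which closes by thermal 6π electrocyclisation between the ketene carbon and the indolyl-bearing vinyl carbon to cyclohexadienone 16, and enolisation then gives the hydroquinone, a net ring expansion by two carbons. The closest known reaction type is the thermal rearrangement of 4-alkenyl-4-hydroxycyclobutenones to hydroquinones (Moore-type squarate ring expansion). The six-membered ring is closed in the disrotatory 6π mode with formation of one C–C bond, and no other ring is formed. The sp3 carbon of 16 arises without control and is destroyed by aromatisation, so no stereocentre has to be set. The step needs outward rotation of the hydroxyl group so that the methoxyvinyl arm turns inward next to the ketene; the donor character of the hydroxyl on the carbinol carbon secures this torquoselectivity, and the (Z)-enol ether keeps the silylindolyl group on the outside of the closing terminus. The substitution pattern (para methoxy groups, para indolyl groups) is fixed by the connectivity of 14 and cannot scramble.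

**Step 8**
Reactants: 17 2,5-dimethoxy-3-[2-(2-methylbut-3-en-2-yl)-7-(3-methylbut-2-en-1-yl)-1H-indol-3-yl]-6-[1-(triisopropylsilyl)-1H-indol-3-yl]benzene-1,4-diol
Product: 19 3-(1H-indol-3-yl)-2,5-dimethoxy-6-[2-(2-methylbut-3-en-2-yl)-7-(3-methylbut-2-en-1-yl)-1H-indol-3-yl]cyclohexa-2,5-diene-1,4-dione, via hydroquinone 18 (not isolated)
Conditions: Bu4NF, AcOH, THF, 0 °C, argon; then Ag2O, rt
Reagents that add atoms: none
Why: Buffered fluoride should cleave the N–Si bond under conditions that leave the methoxy groups alone, and Ag2O should oxidise the electron-rich hydroquinone to the quinone without touching the indoles or the alkenes.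

**Compound list**

1 | 1H-indole-3-carbaldehyde | O=Cc1c[nH]c2ccccc12 | starting material
2 | 1-(triisopropylsilyl)-1H-indole-3-carbaldehyde | O=Cc1cn([Si](C(C)C)(C(C)C)C(C)C)c2ccccc12 | intermediate
3 | 3-[(Z)-2-methoxyethenyl]-1-(triisopropylsilyl)-1H-indole | CO/C=C\c1cn([Si](C(C)C)(C(C)C)C(C)C)c2ccccc12 | intermediate
4 | (2-bromophenyl)hydrazine hydrochloride | NNc1ccccc1Br.Cl | starting material
5 | 3,3-dimethylpent-4-en-2-one | CC(=O)C(C)(C)C=C | starting material
6 | 3,3-dimethylpent-4-en-2-one (2-bromophenyl)hydrazone | CC(=NNc1ccccc1Br)C(C)(C)C=C | intermediate (not isolated)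
7 | 7-bromo-2-(2-methylbut-3-en-2-yl)-1H-indole | C=CC(C)(C)c1cc2cccc(Br)c2[nH]1 | intermediate
8 | 2-(2-methylbut-3-en-2-yl)-7-(3-methylbut-2-en-1-yl)-1H-indole | C=CC(C)(C)c1cc2cccc(CC=C(C)C)c2[nH]1 | intermediate
9 | 3,4-dichlorocyclobut-3-ene-1,2-dione (squaric acid dichloride) | O=C1C(Cl)=C(Cl)C1=O | starting material
10 | 3-chloro-4-[2-(2-methylbut-3-en-2-yl)-7-(3-methylbut-2-en-1-yl)-1H-indol-3-yl]cyclobut-3-ene-1,2-dione | O=C1C(=O)C(c2c(C(C)(C)C=C)[nH]c3c(CC=C(C)C)cccc23)=C1Cl | intermediate (not isolated)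
11 | 3-methoxy-4-[2-(2-methylbut-3-en-2-yl)-7-(3-methylbut-2-en-1-yl)-1H-indol-3-yl]cyclobut-3-ene-1,2-dione | COC1=C(c2c(C(C)(C)C=C)[nH]c3c(CC=C(C)C)cccc23)C(=O)C1=O | intermediate
12 | {(Z)-1-methoxy-2-[1-(triisopropylsilyl)-1H-indol-3-yl]ethenyl}lithium | [Li]/C(OC)=C/c1cn([Si](C(C)C)(C(C)C)C(C)C)c2ccccc12 | intermediate (not isolated)
13 | sodium salt (indol-1-ide) of 11 | COC1=C(c2c(C(C)(C)C=C)[n-]c3c(CC=C(C)C)cccc23)C(=O)C1=O.[Na+] | intermediate (not isolated)
14 | 4-hydroxy-2-methoxy-4-{(Z)-1-methoxy-2-[1-(triisopropylsilyl)-1H-indol-3-yl]ethenyl}-3-[2-(2-methylbut-3-en-2-yl)-7-(3-methylbut-2-en-1-yl)-1H-indol-3-yl]cyclobut-2-en-1-one (racemic) | COC1=C(c2c(C(C)(C)C=C)[nH]c3c(CC=C(C)C)cccc23)C(O)(/C(OC)=C/c2cn([Si](C(C)C)(C(C)C)C(C)C)c3ccccc23)C1=O | intermediate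
15 | (3E,5Z)-4-hydroxy-2,5-dimethoxy-3-[2-(2-methylbut-3-en-2-yl)-7-(3-methylbut-2-en-1-yl)-1H-indol-3-yl]-6-[1-(triisopropylsilyl)-1H-indol-3-yl]hexa-1,3,5-trien-1-one | O=C=C(OC)/C(c1c(C(C)(C)C=C)[nH]c2c(CC=C(C)C)cccc12)=C(O)\C(OC)=C\c1cn([Si](C(C)C)(C(C)C)C(C)C)c2ccccc12 | intermediate (not isolated)
16 | 4-hydroxy-2,5-dimethoxy-3-[2-(2-methylbut-3-en-2-yl)-7-(3-methylbut-2-en-1-yl)-1H-indol-3-yl]-6-[1-(triisopropylsilyl)-1H-indol-3-yl]cyclohexa-2,4-dien-1-one (racemic) | COC1=C(c2c(C(C)(C)C=C)[nH]c3c(CC=C(C)C)cccc23)C(O)=C(OC)C(c2cn([Si](C(C)C)(C(C)C)C(C)C)c3ccccc23)C1=O | intermediate (not isolated)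
17 | 2,5-dimethoxy-3-[2-(2-methylbut-3-en-2-yl)-7-(3-methylbut-2-en-1-yl)-1H-indol-3-yl]-6-[1-(triisopropylsilyl)-1H-indol-3-yl]benzene-1,4-diol | COc1c(O)c(-c2cn([Si](C(C)C)(C(C)C)C(C)C)c3ccccc23)c(OC)c(O)c1-c1c(C(C)(C)C=C)[nH]c2c(CC=C(C)C)cccc12 | intermediate
18 | 3-(1H-indol-3-yl)-2,5-dimethoxy-6-[2-(2-methylbut-3-en-2-yl)-7-(3-methylbut-2-en-1-yl)-1H-indol-3-yl]benzene-1,4-diol | COc1c(O)c(-c2c[nH]c3ccccc23)c(OC)c(O)c1-c1c(C(C)(C)C=C)[nH]c2c(CC=C(C)C)cccc12 | intermediate (not isolated)
19 | 3-(1H-indol-3-yl)-2,5-dimethoxy-6-[2-(2-methylbut-3-en-2-yl)-7-(3-methylbut-2-en-1-yl)-1H-indol-3-yl]cyclohexa-2,5-diene-1,4-dione | C=CC(C)(C)c1[nH]c2c(CC=C(C)C)cccc2c1C1=C(OC)C(=O)C(c2c[nH]c3ccccc23)=C(OC)C1=O | target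

**Totals**

Total step count: 8.
Longest linear sequence: 6 steps (steps 3, 4, 5, 6, 7, 8, from 4 and 5).

**Steps most likely to fail**

Step 6. The alkenyllithium may attack the other carbonyl group if the indolide does not mask it well enough, may attack the methoxy-bearing ring carbon, or may add too slowly to the anionic dione. The fallback inverts the order of bond formation so that connectivity alone fixes the regiochemistry; it sets out from 3 and 8 and comes back to the route at 14. Alkenyllithium 12, made from 3 as in step 6, is added to commercial dimethyl squarate (THF, −78 °C) to give 4-hydroxy-2,3-dimethoxy-4-{(Z)-1-methoxy-2-[1-(triisopropylsilyl)-1H-indol-3-yl]ethenyl}cyclobut-2-en-1-one F1. This is silylated (Me3SiCl, Et3N, CH2Cl2) to its trimethylsilyl ether 2,3-dimethoxy-4-{(Z)-1-methoxy-2-[1-(triisopropylsilyl)-1H-indol-3-yl]ethenyl}-4-[(trimethylsilyl)oxy]cyclobut-2-en-1-one F2. Indole 8 is brominated at C3 (N-bromosuccinimide, THF, −78 °C) to 3-bromo-2-(2-methylbut-3-en-2-yl)-7-(3-methylbut-2-en-1-yl)-1H-indole F3. Treatment with KH and then t-BuLi (THF, −78 °C) converts this into the 1-potassio-3-lithio indole F4. F4 is added to the remaining carbonyl group of F2 to give the adduct 3,4-dimethoxy-2-{(Z)-1-methoxy-2-[1-(triisopropylsilyl)-1H-indol-3-yl]ethenyl}-1-[2-(2-methylbut-3-en-2-yl)-7-(3-methylbut-2-en-1-yl)-1H-indol-3-yl]-2-[(trimethylsilyl)oxy]cyclobut-3-en-1-ol F5, which is not isolated. Dilute aqueous HCl in THF at 0 °C should then expel methanol and the silyl group with allylic transposition to give 14. This is the established sequential double organolithium addition to a squarate ester, in which the first nucleophile ends on the carbinol carbon and the second on the neighbouring ring sp2 carbon.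

Step 3. The acidic medium may degrade or cyclise the 1,1-dimethylallyl group, and the sigmatropic step of the ortho-bromo ene-hydrazine may be sluggish. The fallback builds the pyrrole ring by palladium catalysis instead; it sets out from 5 and comes back to the route at 7. Commercial 2-bromo-6-iodoaniline is condensed with 5 and cyclised in one operation (Pd(OAc)2, 1,4-diazabicyclo[2.2.2]octane, DMF, 105 °C) through N-(2-bromo-6-iodophenyl)-3,3-dimethylpent-4-en-2-imine F6 (not isolated). The enamine tautomer of F6 undergoes intramolecular Heck-type closure at the carbon–iodine bond, which reacts in preference to the carbon–bromine bond, to give 7.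

Step 7. Ring opening may occur with the hydroxyl group turned inward, the ketene may be captured by the hydroxyl group (lactonisation) before electrocyclisation, or the push–pull cyclobutenone may open too slowly. The fallback assembles the quinone from a preformed six-membered ring; it sets out from 8 and comes back to the route at 19. Acid-promoted conjugate addition of 8 to commercial 2,5-dichloro-1,4-benzoquinone (AcOH, rt) gives 2,5-dichloro-3-[2-(2-methylbut-3-en-2-yl)-7-(3-methylbut-2-en-1-yl)-1H-indol-3-yl]benzene-1,4-diol F7. This is reoxidised (2,3-dichloro-5,6-dicyano-1,4-benzoquinone) to 2,5-dichloro-3-[2-(2-methylbut-3-en-2-yl)-7-(3-methylbut-2-en-1-yl)-1H-indol-3-yl]cyclohexa-2,5-diene-1,4-dione F8. The same addition with commercial indole gives 2,5-dichloro-3-(1H-indol-3-yl)-6-[2-(2-methylbut-3-en-2-yl)-7-(3-methylbut-2-en-1-yl)-1H-indol-3-yl]benzene-1,4-diol F9, and reoxidation gives 2,5-dichloro-3-(1H-indol-3-yl)-6-[2-(2-methylbut-3-en-2-yl)-7-(3-methylbut-2-en-1-yl)-1H-indol-3-yl]cyclohexa-2,5-diene-1,4-dione F10. NaOMe in MeOH at 0 °C should then replace both chlorides by addition–elimination to give 19.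

**Further compounds**

F1 | step 6 | 4-hydroxy-2,3-dimethoxy-4-{(Z)-1-methoxy-2-[1-(triisopropylsilyl)-1H-indol-3-yl]ethenyl}cyclobut-2-en-1-one | COC1=C(OC)C(O)(/C(OC)=C/c2cn([Si](C(C)C)(C(C)C)C(C)C)c3ccccc23)C1=O
F2 | step 6 | 2,3-dimethoxy-4-{(Z)-1-methoxy-2-[1-(triisopropylsilyl)-1H-indol-3-yl]ethenyl}-4-[(trimethylsilyl)oxy]cyclobut-2-en-1-one | COC1=C(OC)C(O[Si](C)(C)C)(/C(OC)=C/c2cn([Si](C(C)C)(C(C)C)C(C)C)c3ccccc23)C1=O
F3 | step 6 | 3-bromo-2-(2-methylbut-3-en-2-yl)-7-(3-methylbut-2-en-1-yl)-1H-indole | C=CC(C)(C)c1[nH]c2c(CC=C(C)C)cccc2c1Br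
F4 | step 6 | 3-lithio-2-(2-methylbut-3-en-2-yl)-7-(3-methylbut-2-en-1-yl)-1-potassioindole | C=CC(C)(C)c1c([Li])c2cccc(CC=C(C)C)c2n1[K]
F5 | step 6 | 3,4-dimethoxy-2-{(Z)-1-methoxy-2-[1-(triisopropylsilyl)-1H-indol-3-yl]ethenyl}-1-[2-(2-methylbut-3-en-2-yl)-7-(3-methylbut-2-en-1-yl)-1H-indol-3-yl]-2-[(trimethylsilyl)oxy]cyclobut-3-en-1-ol | COC1=C(OC)C(O)(c2c(C(C)(C)C=C)[nH]c3c(CC=C(C)C)cccc23)C1(O[Si](C)(C)C)/C(OC)=C/c1cn([Si](C(C)C)(C(C)C)C(C)C)c2ccccc12
F6 | step 3 | N-(2-bromo-6-iodophenyl)-3,3-dimethylpent-4-en-2-imine | CC(=Nc1c(Br)cccc1I)C(C)(C)C=C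
F7 | step 7 | 2,5-dichloro-3-[2-(2-methylbut-3-en-2-yl)-7-(3-methylbut-2-en-1-yl)-1H-indol-3-yl]benzene-1,4-diol | Oc1cc(Cl)c(O)c(-c2c(C(C)(C)C=C)[nH]c3c(CC=C(C)C)cccc23)c1Cl
F8 | step 7 | 2,5-dichloro-3-[2-(2-methylbut-3-en-2-yl)-7-(3-methylbut-2-en-1-yl)-1H-indol-3-yl]cyclohexa-2,5-diene-1,4-dione | O=C1C(Cl)=C(c2c(C(C)(C)C=C)[nH]c3c(CC=C(C)C)cccc23)C(=O)C(Cl)=C1
F9 | step 7 | 2,5-dichloro-3-(1H-indol-3-yl)-6-[2-(2-methylbut-3-en-2-yl)-7-(3-methylbut-2-en-1-yl)-1H-indol-3-yl]benzene-1,4-diol | Oc1c(Cl)c(-c2c(C(C)(C)C=C)[nH]c3c(CC=C(C)C)cccc23)c(O)c(Cl)c1-c1c[nH]c2ccccc12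
F10 | step 7 | 2,5-dichloro-3-(1H-indol-3-yl)-6-[2-(2-methylbut-3-en-2-yl)-7-(3-methylbut-2-en-1-yl)-1H-indol-3-yl]cyclohexa-2,5-diene-1,4-dione | O=C1C(Cl)=C(c2c(C(C)(C)C=C)[nH]c3c(CC=C(C)C)cccc23)C(=O)C(Cl)=C1c1c[nH]c2ccccc12
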